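## The problem

The target is a B-type procyanidin trimer. An upper (−)-epicatechin 3-O-gallate (unit T) is bonded through its C4 to C6 of a middle (−)-epicatechin 3-O-gallate (unit M), and C4 of unit M is bonded to C8 of a terminal (+)-catechin (unit B). The 4→8 bond follows the innate nucleophilicity of a flavan ring A, whereas the 4→6 bond goes against it and has to be enforced. Of the eight stereocentres, C2/C3 of units M and B can be taken from the chiral pool, and C4 of unit M is set in the usual way trans to its C3 oxygen. The contiguous triad C2–C3–C4 of unit T (2,3-cis, 3,4-trans) is the open problem: ring A of unit M insulates it from the stereocentres of unit M, so nothing elsewhere in the molecule can be relied on to fix its absolute sense. The two galloyl esters do not survive organometallic, hydride or alkoxide reagents, the interflavan bonds are acid-labile once the phenols are free, and the free polyphenol is sensitive to air and base. All nineteen hydroxyl groups that end up free are therefore carried as benzyl ethers to a final hydrogenolysis. The feature that invites an unconventional ring closure is C4 of unit T. It lies between two phloroglucinol-type rings (C4a of unit T and C6 of unit M, each with two ortho oxygens) and so supports a long-lived diarylmethyl cation. C2 of unit T, flanked by O1 and the catechol ring and adjacent to the C3 acyloxy group, can then carry the charge as an oxocarbenium that the galloyl carbonyl can bridge.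

## Retrosynthesis

Unit labels: T (upper), M (middle), B (terminal). "MB-6-yl" means the residue bonded through C6 of unit M of 8-bromo-3-O-TBS-5,7,3',4'-tetra-O-benzyl-(−)-epicatechin-(4β→8)-3,5,7,3',4'-penta-O-benzyl-(+)-catechin.

**35 ⇒ 34.** All nineteen O–benzyl bonds and the C8–Br bond of unit M are cut in one hydrogenolysis. Benzyl is preferred to silyl or acyl protection because its removal needs neither base nor fluoride at the free-polyphenol stage. The bromine, which served as a regiochemical blocking group, leaves in the same operation. The forward step must cleave an aryl bromide and benzyl ethers without touching two aryl esters or the interflavan bonds, so the HBr formed is buffered.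

**34 ⇒ 33 + 27, 33 ⇒ 32.** The ester C–O bond of the unit M gallate is cut, and the liberated 3-OH is traced back to a TBS ether. This ester is cut late because an acyl group on O3 of unit M could not pass the Grignard step that joins the fragments. The unit T gallate is not cut, since it is a working part of the key step. The forward reactions are a desilylation that spares an aryl ester and the acylation of a hindered secondary alcohol.

**32 ⇒ 29 (key cut).** The C3–C4 bond of unit T is cut and its ring C opened, which leads to the diarylmethyl methyl ether 29 carrying a (Z)-enol gallate on the phenolic oxygen.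
- *Against the neighbouring cuts.* Cutting C4(T)–C6(M) is the classical Friedel–Crafts disconnection; it needs a complete, C4-activated epicatechin gallate and must discriminate C6 of unit M from C6 of unit B. Here both aryl–C4 bonds stay in the precursor, where a carbonyl addition makes them, and the three stereocentres of unit T arise in one event. Cutting C4–C4a or O1–C2 would each leave two stereocentres to be made beforehand.
- *Simplification.* 29 has one ring and three stereocentres fewer, and the T portion is achiral in every respect that matters.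
- *Demands on the forward step.* It needs 6-endo attack of the enol carbon on the cation, 3,4-trans and 2,3-cis relationships, and the right sense relative to units M and B.
- *Two design decisions.* The enol geometry is not irrelevant: C2 becomes planar but C3 does not, and only the Z isomer (gallate oxygen cis to the aryloxy oxygen) carries the acyloxy group into the pseudoaxial position trans to the pseudoaxial C4 aryl. The carbinol is kept and ionised as its methyl ether, which survives the steps that build the enol ester and needs no unmasking.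

**29 ⇒ 25 + 27, 25 ⇒ 24 ⇒ 23 ⇒ 22.** The enol ester O–acyl bond is cut to the α-aryloxy-α-aryl aldehyde 25 and the acid chloride 27. A chelated lithium enolate should place the two oxygens cis, which is the geometry needed. The aldehyde is traced through the primary alcohol 24 and its triethylsilyl ether 23 to the carbinol 22; these are functional-group changes only. The methyl ether is installed under basic conditions so that the diaryl carbinol is never exposed to acid before the key step.

**22 ⇒ 10 + 20.** The C4(T)–C6(M) bond is cut as an aryl-metal addition to an aldehyde. The alternative polarity (formyl on the dimer, metal on the small ring) would need a regiochemically defined 2-halo-3,5-dibenzyloxyphenol, whereas 20 derives from a salicylaldehyde of unambiguous substitution. The precursors are a dimer and a small racemic aldehyde, roughly halving the size. The forward step must metalate C6 of unit M and nothing else, hence iodine at C6 beside bromine at C8.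

**10 ⇒ 9 + 3, back to 4 and 1.** The interflavan C4(M)–C8(B) bond is cut as a Lewis-acid C4-arylation, the standard way to make 4β→8 bonds. Electrophile 9 carries both halogens before the coupling, because halogenating the dimer could not tell C6 of unit M from C6 of unit B. 9 comes from (−)-epicatechin 4 by benzylation, C4 oxidation, silylation and two ring A halogenations (C8 first, then C6). 3 is perbenzylated (+)-catechin 1.

**20 ⇒ 19 ⇒ 18 ⇒ 17 ⇒ 12 + 16.** The aryl ether C–O bond is cut to the salicylaldehyde 12 and the α-bromo ester 16, a Williamson reaction on an activated secondary bromide. The ester is then brought to the protected alcohol level so that no enolisable carbonyl sits ortho to the formyl group when the organometallic arrives. 12 is dibenzylated 2,4,6-trihydroxybenzaldehyde 11. 16 comes from 3,4-dihydroxyphenylacetic acid 13 through 14.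

## Roads not taken

**Alternative 1:** the cut removes ring A of unit M altogether (C4a–C8a, C5–C6 and C8–C8a).
- *Forward step.* The cyclobutenone A2, carrying a silyl-protected unit T through C4 of the flavan, would be heated with the siloxyalkyne A3. Electrocyclic opening, [2+2] addition to the alkyne, a second opening and a six-electron closure would give the phenol A1, with the flavanyl group at the future C6, the hydroxyl at C8a and the acetal carbon at C4a.
- *Merits.* The 4→6 pattern is fixed by pericyclic connectivity, so there is no competition with C8 and no blocking halogen. The conditions are neutral. Unit T enters as a derivative of 4 with all three stereocentres already secure. On that last point this road is better than the chosen one.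
- *Weak points.* A1 has none of ring C of unit M: C2, C3, the catechol ring and the bond to unit B would need a de novo enantioselective flavan-3-ol synthesis and a C4 arylation on a substrate that already carries unit T. Three differently protected oxygens must be levelled. Joining a 3-alkoxycyclobutenone to C4 of a flavan is itself unsolved.
- *Comparison.* The chosen plan takes units M and B ready-made from 4 and 1 and stands three steps from the target after its key step. It pays for this with the stereochemical risk in unit T.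

**Alternative 2:** the cut is C4–C4a of unit M.
- *Forward step.* In the aryl ether A5, BF3·OEt2 would open the trans-epoxide at the carbon bearing catechin C8, and an ortho carbon of the ether ring would attack with inversion (6-endo) to give A4 with a free 3-OH on unit M.
- *Merits.* The ether ring carries unit T para to oxygen, so its two ortho carbons are equivalent and the 4→6 pattern needs no blocking group. C3 and C4 follow stereospecifically from the epoxide, and the 3-OH emerges ready for galloylation. Lewis-acid epoxide–arene cyclisation is a known reaction type, and the absolute configuration would rest on a reagent-controlled epoxidation. In mechanistic security and absolute stereocontrol this road is ahead of the chosen one.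
- *Weak points.* An epoxide whose benzylic carbon bears a 2,4,6-trioxygenated ring ionises very easily, so inversion can be lost and rearrangement to a carbonyl compound competes. The epoxide, the C2 aryl ether centre and the T-bearing phenol (whose C-arylation regiochemistry is itself ambiguous) must all be made de novo with unit T and its gallate on board. Unit M no longer comes from 4.
- *Comparison.* The chosen plan builds only the ring of unit T on a dimer made from the chiral pool by standard steps, in a shorter sequence, but it has no reagent-controlled source of absolute configuration.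

**Alternative 3:** the cut is the C8a–O1 bond of unit T.
- *Forward step.* m-Chloroperbenzoic acid with Sc(OTf)3 would convert the indanone A7 by aryl migration (Baeyer–Villiger) into the dihydrocoumarin A6.
- *Merits.* The electron-rich aryl group migrates reliably. C4 of unit T could be set first by a catalyst-controlled conjugate addition and then relay its configuration to C3 and C2 within the ring. That is a sounder logic for absolute control than the chosen plan offers.
- *Weak points.* A peracid and a strong Lewis acid meet five very electron-rich arenes with free ring positions, and arene oxidation is likely. A6 still lacks the catechol ring, the C3 oxygen and the C2 stereocentre, so aryl addition to the lactone, α-oxygenation and a reductive closure must follow on a trimer-sized substrate. Making A7 needs the hindered, protodemetalation-prone C6 position of the dimer as the aryl donor.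
- *Comparison.* The chosen plan avoids oxidants after the dimer stage and makes the ring and all three centres of unit T in one step. It concedes that its absolute control rests on an ion pair and not on a precedented catalytic step.

Key step: step 21

Assumption: the diaryl carbinol is carried and ionised as its methyl ether (a change of leaving group only), and commercial 2,4,6-trihydroxybenzaldehyde, 3,4-dihydroxyphenylacetic acid and 3,4,5-tris(benzyloxy)benzoic acid supply the phloroglucinol-, catechol- and gallic acid-derived carbons.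

## Steps

Step 1
Reactants: 1 (+)-catechin
Product: 2 5,7,3',4'-tetra-O-benzyl-(+)-catechin
Conditions: BnBr (4.4 equiv), K2CO3, DMF, 0 °C → rt
Reagents that add atoms: benzyl bromide, BrCc1ccccc1
Why: Williamson etherification; carbonate deprotonates only the four phenols, so the secondary 3-OH stays free and the 2,3-trans ring is not epimerised.

Step 2
Reactants: 2 5,7,3',4'-tetra-O-benzyl-(+)-catechin
Product: 3 3,5,7,3',4'-penta-O-benzyl-(+)-catechin
Conditions: NaH, BnBr, Bu4NI (cat.), DMF, 0 °C → rt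
Reagents that add atoms: benzyl bromide, BrCc1ccccc1
Why: Williamson etherification of the secondary alcohol through its sodium alkoxide; O3 of unit B must be blocked so that the later acylations cannot reach it.

Step 3
Reactants: 4 (−)-epicatechin
Product: 5 5,7,3',4'-tetra-O-benzyl-(−)-epicatechin
Conditions: BnBr (4.4 equiv), K2CO3, DMF, 0 °C → rt
Reagents that add atoms: benzyl bromide, BrCc1ccccc1
Why: Williamson etherification of the four phenols under carbonate, which leaves the 3-OH free and does not open the 2,3-cis pyran ring.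

Step 4
Reactants: 5 5,7,3',4'-tetra-O-benzyl-(−)-epicatechin
Product: 6 5,7,3',4'-tetra-O-benzyl-4β-(2-ethoxyethoxy)-(−)-epicatechin (4-alkoxy trans to 3-OH)
Conditions: DDQ (2 equiv), 2-ethoxyethanol (5 equiv), CH2Cl2, rt
Reagents that add atoms: 2-ethoxyethanol, CCOCCO
Why: Benzylic oxidation by hydride abstraction; DDQ takes hydride from C4 and the ring A-stabilised cation is trapped by the alcohol on the face opposite the C3 oxygen, which sets the 3,4-trans (4β) ether.

Step 5
Reactants: 6 5,7,3',4'-tetra-O-benzyl-4β-(2-ethoxyethoxy)-(−)-epicatechin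
Product: 7 3-O-TBS-5,7,3',4'-tetra-O-benzyl-4β-(2-ethoxyethoxy)-(−)-epicatechin
Conditions: TBSCl, imidazole, DMAP (cat.), DMF, 40 °C
Reagents that add atoms: tert-butyldimethylsilyl chloride, CC(C)(C)[Si](C)(C)Cl
Why: Silylation of the secondary alcohol under basic conditions that do not ionise the acid-labile C4 ether; the silyl ether is the only O3 protection that survives the later Grignard step.

Step 6
Reactants: 7 3-O-TBS-5,7,3',4'-tetra-O-benzyl-4β-(2-ethoxyethoxy)-(−)-epicatechin
Product: 9 8-bromo-6-iodo-3-O-TBS-5,7,3',4'-tetra-O-benzyl-4β-(2-ethoxyethoxy)-(−)-epicatechin, via 8-bromo compound 8 (not isolated)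
Conditions: NBS (1.0 equiv), CH2Cl2, −78 → 0 °C; then NIS (1.2 equiv), 0 °C → rt
Reagents that add atoms: N-bromosuccinimide, O=C1CCC(=O)N1Br; N-iodosuccinimide, O=C1CCC(=O)N1I
Why: Electrophilic aromatic halogenation; C8 is the most reactive site of a 5,7-dialkoxyflavan and takes bromine, leaving only C6 for iodine. The two different halogens later allow metalation at C6 alone.

Step 7
Reactants: 9 8-bromo-6-iodo-3-O-TBS-5,7,3',4'-tetra-O-benzyl-4β-(2-ethoxyethoxy)-(−)-epicatechin; 3 3,5,7,3',4'-penta-O-benzyl-(+)-catechin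
Product: 10 8-bromo-6-iodo-3-O-TBS-5,7,3',4'-tetra-O-benzyl-(−)-epicatechin-(4β→8)-3,5,7,3',4'-penta-O-benzyl-(+)-catechin
Conditions: 3 (2 equiv), TMSOTf (0.2 equiv), CH2Cl2, −78 °C; then Et3N
Reagents that add atoms: none
Why: Lewis-acid Friedel–Crafts C4-arylation; the C4 ether ionises and C8 of 3, the most nucleophilic ring A position, attacks trans to the 3-OTBS group (4β). Both nucleophilic sites of the electrophile are halogenated, so it cannot oligomerise.

Step 8
Reactants: 11 2,4,6-trihydroxybenzaldehyde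
Product: 12 2,4-bis(benzyloxy)-6-hydroxybenzaldehyde
Conditions: BnBr (2.05 equiv), K2CO3, DMF, rt
Reagents that add atoms: benzyl bromide, BrCc1ccccc1
Why: Williamson etherification; after the para and one ortho hydroxyl have reacted, the last hydroxyl is hydrogen-bonded to the formyl group, is much less nucleophilic and stays free.

Step 9
Reactants: 13 3,4-dihydroxyphenylacetic acid
Product: 14 benzyl [3,4-bis(benzyloxy)phenyl]acetate
Conditions: BnBr (3.3 equiv), K2CO3, DMF, 60 °C
Reagents that add atoms: benzyl bromide, BrCc1ccccc1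
Why: O-Alkylation of both phenols and of the carboxylate in one operation.

Step 10
Reactants: 14 benzyl [3,4-bis(benzyloxy)phenyl]acetate
Product: 16 benzyl bromo[3,4-bis(benzyloxy)phenyl]acetate (racemic), via lithium ester enolate 15 (not isolated)
Conditions: LiHMDS, THF, −78 °C; then NBS, −78 °C
Reagents that add atoms: N-bromosuccinimide, O=C1CCC(=O)N1Br
Why: α-Bromination of an ester enolate; ionic conditions are chosen because radical bromination would also attack the benzyl ether methylenes.

Step 11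
Reactants: 12 2,4-bis(benzyloxy)-6-hydroxybenzaldehyde; 16 benzyl bromo[3,4-bis(benzyloxy)phenyl]acetate
Product: 17 benzyl 2-[3,5-bis(benzyloxy)-2-formylphenoxy]-2-[3,4-bis(benzyloxy)phenyl]acetate (racemic)
Conditions: K2CO3, acetone, rt
Reagents that add atoms: none
Why: Williamson ether synthesis by SN2 displacement on an activated secondary α-bromo ester; mild carbonate at room temperature keeps the product ester from closing by aldol addition onto the ortho formyl group.

Step 12
Reactants: 17 benzyl 2-[3,5-bis(benzyloxy)-2-formylphenoxy]-2-[3,4-bis(benzyloxy)phenyl]acetate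
Product: 18 2-[3,5-bis(benzyloxy)-2-(hydroxymethyl)phenoxy]-2-[3,4-bis(benzyloxy)phenyl]ethan-1-ol (racemic)
Conditions: LiAlH4, THF, 0 °C
Reagents that add atoms: none
Why: Hydride reduction of ester and aldehyde together; it removes the enolisable carbonyl that could otherwise condense with the ortho formyl group.

Step 13
Reactants: 18 2-[3,5-bis(benzyloxy)-2-(hydroxymethyl)phenoxy]-2-[3,4-bis(benzyloxy)phenyl]ethan-1-ol
Product: 19 2,4-bis(benzyloxy)-6-{1-[3,4-bis(benzyloxy)phenyl]-2-hydroxyethoxy}benzaldehyde (racemic)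
Conditions: MnO2 (activated, excess), CH2Cl2, rt
Reagents that add atoms: none
Why: Chemoselective MnO2 oxidation of the benzylic alcohol; the aliphatic primary alcohol is not oxidised.

Step 14
Reactants: 19 2,4-bis(benzyloxy)-6-{1-[3,4-bis(benzyloxy)phenyl]-2-hydroxyethoxy}benzaldehyde
Product: 20 2,4-bis(benzyloxy)-6-{1-[3,4-bis(benzyloxy)phenyl]-2-(triethylsilyloxy)ethoxy}benzaldehyde (racemic)
Conditions: TESCl, imidazole, CH2Cl2, 0 °C
Reagents that add atoms: chlorotriethylsilane, CC[Si](CC)(CC)Cl
Why: Silylation of the primary alcohol; a primary TES ether can later be removed by fluoride in the presence of the hindered secondary TBS ether.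

Step 15
Reactants: 10 8-bromo-6-iodo dimer; 20 2,4-bis(benzyloxy)-6-{1-[3,4-bis(benzyloxy)phenyl]-2-(triethylsilyloxy)ethoxy}benzaldehyde
Product: 22 {2,4-bis(benzyloxy)-6-[1-(3,4-bis(benzyloxy)phenyl)-2-(triethylsilyloxy)ethoxy]phenyl}(MB-6-yl)methanol (mixture of epimers at the carbinol and side-chain carbons), via arylmagnesium chloride 21 (not isolated)
Conditions: i-PrMgCl·LiCl (1.1 equiv), THF, −20 → 0 °C; then 20 (1.3 equiv), −40 °C → rt
Reagents that add atoms: none
Why: Iodine–magnesium exchange followed by Grignard addition to an aldehyde; the exchange takes the C–I bond and leaves C–Br. The two new stereocentres need no control because both become trigonal before the key step.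

Step 16
Reactants: 22 bis-aryl carbinol
Product: 23 methyl ether of 22: 1-[methoxy(MB-6-yl)methyl]-2,4-bis(benzyloxy)-6-[1-(3,4-bis(benzyloxy)phenyl)-2-(triethylsilyloxy)ethoxy]benzene
Conditions: NaH, MeI, THF/DMF, 0 °C → rt
Reagents that add atoms: iodomethane, CI
Why: Williamson methylation of the hindered alkoxide; basic conditions avoid ionising the carbinol, and the methyl ether is inert to the fluoride, oxidation and enolate steps that follow.

Step 17
Reactants: 23 methyl ether with primary TES ether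
Product: 24 2-[3,4-bis(benzyloxy)phenyl]-2-{3,5-bis(benzyloxy)-2-[methoxy(MB-6-yl)methyl]phenoxy}ethan-1-ol
Conditions: TBAF (1.1 equiv), THF, 0 °C
Reagents that add atoms: none
Why: Fluoride desilylation; the unhindered primary TES ether is cleaved far faster than the axial secondary TBS ether of unit M.

Step 18
Reactants: 24 primary alcohol
Product: 25 2-[3,4-bis(benzyloxy)phenyl]-2-{3,5-bis(benzyloxy)-2-[methoxy(MB-6-yl)methyl]phenoxy}acetaldehyde (used crude)
Conditions: Dess–Martin periodinane, pyridine, CH2Cl2, 0 °C → rt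
Reagents that add atoms: none
Why: Dess–Martin oxidation of a primary alcohol under buffered, non-acidic conditions that leave the benzhydryl methyl ether and the electron-rich arenes alone.

Step 19
Reactants: 26 3,4,5-tris(benzyloxy)benzoic acid
Product: 27 3,4,5-tris(benzyloxy)benzoyl chloride
Conditions: (COCl)2, DMF (cat.), CH2Cl2, rt
Reagents that add atoms: oxalyl chloride, O=C(Cl)C(=O)Cl
Why: Standard conversion of a carboxylic acid into its chloride through the Vilsmeier-type chloroiminium catalyst.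

Step 20
Reactants: 25 α-aryloxy-α-aryl acetaldehyde; 27 3,4,5-tris(benzyloxy)benzoyl chloride
Product: 29 (Z)-2-[3,4-bis(benzyloxy)phenyl]-2-{3,5-bis(benzyloxy)-2-[methoxy(MB-6-yl)methyl]phenoxy}ethenyl 3,4,5-tris(benzyloxy)benzoate (gallate oxygen cis to aryloxy oxygen), via lithium Z-enolate 28 (not isolated)
Conditions: LiHMDS (1.05 equiv), THF, −78 °C; then 27, −78 → −40 °C
Reagents that add atoms: none
Why: O-Acylation of an aldehyde enolate; C-acylation is blocked because the α-carbon is fully substituted. The Z geometry should follow from lithium chelation between the enolate and aryloxy oxygens and from the preference of the catechol ring to lie cis to hydrogen.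

Step 21
Reactants: 29 (Z)-enol gallate methyl ether
Product: 32 benzylated trimer (3-O-gallate on unit T, 8-bromo and 3-O-TBS on unit M), via diarylmethyl cation 30 (not isolated), via dioxolanylium ion 31 (not isolated)
Conditions: 3,3'-bis(2,4,6-triisopropylphenyl)-1,1'-binaphthyl-2,2'-diyl hydrogen phosphate (0.2 equiv; enantiomer chosen for 2R,3R,4R in unit T of 32), Et3SiH (5 equiv), CH2Cl2 (0.002 M), −40 → 0 °C
Reagents that add atoms: none
Why: Proposed new method: the phosphoric acid protonates the methoxy group of 29, and in the resulting ion pair of cation 30 with the chiral phosphate the enol carbon (future C3), made nucleophilic by the aryloxy and catechol-ether donors on C2, attacks the cationic carbon in a 6-endo-trig closure that forms C3–C4 and ring C of unit T; the closest known reactions are Prins-type cation–enol ether cyclisations ended by ionic hydrogenation and acyloxy neighbouring-group participation as in 1,2-trans glycosylation. C4 and C3 are set together: the unit M aryl on the cationic carbon must stand pseudoaxial to avoid peri strain with the C5 benzyloxy group, and the Z enol carries its acyloxy group, cis to O1, into the pseudoaxial position on the opposite face, so the 3,4-trans isomer should result where the E enol would give 3,4-cis. The charge then rests on C2, where the pseudoaxial galloyl carbonyl closes the cis-fused dioxolanylium ion 31 on the face of the C3 oxygen. Et3SiH, too hindered to reduce the shielded diaryl cation at a competitive rate, opens 31 at C2 from the other face, anti to the axial C3–O bond, which is also the Felkin–Anh and half-chair trajectory, so the catechol ring ends cis to the gallate (2,3-cis). The sense of the three new centres relative to units M and B is not secured by the substrate, since the nearest old centres lie beyond ring A of unit M; it is asked of the chiral phosphate counter-ion, and because the outcomes are diastereomers they can be separated. A weak acid is chosen so that the methyl ether ionises while the enol ester is not C-protonated, high dilution keeps the free C6–H of unit B from intercepting the cation, and bromine blocks C8 of unit M. The TBS ether, aryl bromide and benzyl ethers are inert, and the acid is regenerated when the silyl phosphate is methanolysed to Et3SiOMe.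

Step 22
Reactants: 32 benzylated trimer with TBS on unit M
Product: 33 benzylated trimer with 3-O-gallate on unit T and Br at C8 of unit M (free 3-OH on unit M)
Conditions: HF·pyridine, pyridine, THF, 0 °C → rt
Reagents that add atoms: none
Why: Fluoride cleavage of the silyl ether under buffered, non-basic conditions, so the unit T gallate is neither hydrolysed nor able to migrate.

Step 23
Reactants: 33 trimer with free 3-OH on unit M; 27 3,4,5-tris(benzyloxy)benzoyl chloride
Product: 34 fully benzylated trimer bis-gallate with Br at C8 of unit M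
Conditions: 27 (3 equiv), DMAP, Et3N, CH2Cl2, rt
Reagents that add atoms: none
Why: DMAP-catalysed acylation of the hindered axial secondary alcohol with an acid chloride; it is the only free hydroxyl in the molecule.

Step 24
Reactants: 34 fully benzylated bis-gallate
Product: 35 CNP0112921.1
Conditions: H2 (1 atm), Pd(OH)2/C, Et3N (1.1 equiv), THF/MeOH/H2O, rt
Reagents that add atoms: none
Why: Catalytic hydrogenolysis of the nineteen benzyl ethers with hydrodebromination at C8 of unit M; the amine takes up HBr so the acid-labile interflavan bonds and the esters are not exposed to acid. No stereocentre is touched.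

## Compound list

1 | (+)-catechin | Oc1cc(O)c2c(c1)O[C@H](c1ccc(O)c(O)c1)[C@@H](O)C2 | starting material
2 | 5,7,3',4'-tetra-O-benzyl-(+)-catechin | c5ccccc5COc1cc(OCc5ccccc5)c2c(c1)O[C@H](c1ccc(OCc5ccccc5)c(OCc5ccccc5)c1)[C@@H](O)C2 | intermediate
3 | 3,5,7,3',4'-penta-O-benzyl-(+)-catechin | c5ccccc5COc1cc(OCc5ccccc5)c2c(c1)O[C@H](c1ccc(OCc5ccccc5)c(OCc5ccccc5)c1)[C@@H](OCc5ccccc5)C2 | intermediate
4 | (−)-epicatechin | O[C@@H]1Cc2c(O)cc(O)cc2O[C@@H]1c1ccc(O)c(O)c1 | starting material
5 | 5,7,3',4'-tetra-O-benzyl-(−)-epicatechin | O[C@@H]1Cc2c(OCc5ccccc5)cc(OCc5ccccc5)cc2O[C@@H]1c1ccc(OCc5ccccc5)c(OCc5ccccc5)c1 | intermediate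
6 | 5,7,3',4'-tetra-O-benzyl-4β-(2-ethoxyethoxy)-(−)-epicatechin | O[C@@H]1[C@@H](OCCOCC)c2c(OCc5ccccc5)cc(OCc5ccccc5)cc2O[C@@H]1c1ccc(OCc5ccccc5)c(OCc5ccccc5)c1 | intermediate
7 | 3-O-TBS ether of 6 | CC(C)(C)[Si](C)(C)O[C@@H]1[C@@H](OCCOCC)c2c(OCc5ccccc5)cc(OCc5ccccc5)cc2O[C@@H]1c1ccc(OCc5ccccc5)c(OCc5ccccc5)c1 | intermediate
8 | 8-bromo derivative of 7 (formed in the flask) | CC(C)(C)[Si](C)(C)O[C@@H]1[C@@H](OCCOCC)c2c(OCc5ccccc5)cc(OCc5ccccc5)c(Br)c2O[C@@H]1c1ccc(OCc5ccccc5)c(OCc5ccccc5)c1 | intermediate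
9 | 8-bromo-6-iodo derivative of 7 | CC(C)(C)[Si](C)(C)O[C@@H]1[C@@H](OCCOCC)c2c(OCc5ccccc5)c(I)c(OCc5ccccc5)c(Br)c2O[C@@H]1c1ccc(OCc5ccccc5)c(OCc5ccccc5)c1 | intermediate
10 | 8-bromo-6-iodo-3-O-TBS-tetra-O-benzyl-epicatechin-(4β→8)-penta-O-benzyl-catechin | Ic2c(OCc5ccccc5)c(Br)c3c(c2OCc5ccccc5)[C@H](c2c(OCc5ccccc5)cc(OCc5ccccc5)c4c2O[C@H](c2ccc(OCc5ccccc5)c(OCc5ccccc5)c2)[C@@H](OCc5ccccc5)C4)[C@@H](O[Si](C)(C)C(C)(C)C)[C@@H](c2ccc(OCc5ccccc5)c(OCc5ccccc5)c2)O3 | intermediate
11 | 2,4,6-trihydroxybenzaldehyde | O=Cc1c(O)cc(O)cc1O | starting material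
12 | 2,4-bis(benzyloxy)-6-hydroxybenzaldehyde | O=Cc1c(O)cc(OCc5ccccc5)cc1OCc5ccccc5 | intermediate
13 | 3,4-dihydroxyphenylacetic acid | OC(=O)Cc1ccc(O)c(O)c1 | starting material
14 | benzyl [3,4-bis(benzyloxy)phenyl]acetate | O=C(Cc1ccc(OCc5ccccc5)c(OCc5ccccc5)c1)OCc5ccccc5 | intermediate
15 | lithium enolate of 14 (formed in the flask) | [Li]OC(OCc5ccccc5)=Cc1ccc(OCc5ccccc5)c(OCc5ccccc5)c1 | intermediate
16 | benzyl bromo[3,4-bis(benzyloxy)phenyl]acetate | O=C(C(Br)c1ccc(OCc5ccccc5)c(OCc5ccccc5)c1)OCc5ccccc5 | intermediate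
17 | benzyl 2-[3,5-bis(benzyloxy)-2-formylphenoxy]-2-[3,4-bis(benzyloxy)phenyl]acetate | O=Cc1c(OC(C(=O)OCc5ccccc5)c2ccc(OCc5ccccc5)c(OCc5ccccc5)c2)cc(OCc5ccccc5)cc1OCc5ccccc5 | intermediate
18 | 2-[3,5-bis(benzyloxy)-2-(hydroxymethyl)phenoxy]-2-[3,4-bis(benzyloxy)phenyl]ethan-1-ol | OCc1c(OC(CO)c2ccc(OCc5ccccc5)c(OCc5ccccc5)c2)cc(OCc5ccccc5)cc1OCc5ccccc5 | intermediate
19 | 2,4-bis(benzyloxy)-6-{1-[3,4-bis(benzyloxy)phenyl]-2-hydroxyethoxy}benzaldehyde | O=Cc1c(OC(CO)c2ccc(OCc5ccccc5)c(OCc5ccccc5)c2)cc(OCc5ccccc5)cc1OCc5ccccc5 | intermediate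
20 | 2,4-bis(benzyloxy)-6-{1-[3,4-bis(benzyloxy)phenyl]-2-(triethylsilyloxy)ethoxy}benzaldehyde | O=Cc1c(OC(CO[Si](CC)(CC)CC)c2ccc(OCc5ccccc5)c(OCc5ccccc5)c2)cc(OCc5ccccc5)cc1OCc5ccccc5 | intermediate
21 | C6 arylmagnesium chloride of the dimer (formed in the flask) | Cl[Mg]c2c(OCc5ccccc5)c(Br)c3c(c2OCc5ccccc5)[C@H](c2c(OCc5ccccc5)cc(OCc5ccccc5)c4c2O[C@H](c2ccc(OCc5ccccc5)c(OCc5ccccc5)c2)[C@@H](OCc5ccccc5)C4)[C@@H](O[Si](C)(C)C(C)(C)C)[C@@H](c2ccc(OCc5ccccc5)c(OCc5ccccc5)c2)O3 | intermediate
22 | bis-aryl carbinol with TES-protected side chain (epimer mixture) | CC[Si](CC)(CC)OCC(c1ccc(OCc5ccccc5)c(OCc5ccccc5)c1)Oc2cc(OCc5ccccc5)cc(OCc5ccccc5)c2C(O)c2c(OCc5ccccc5)c(Br)c3c(c2OCc5ccccc5)[C@H](c2c(OCc5ccccc5)cc(OCc5ccccc5)c4c2O[C@H](c2ccc(OCc5ccccc5)c(OCc5ccccc5)c2)[C@@H](OCc5ccccc5)C4)[C@@H](O[Si](C)(C)C(C)(C)C)[C@@H](c2ccc(OCc5ccccc5)c(OCc5ccccc5)c2)O3 | intermediate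
23 | methyl ether of 22 | CC[Si](CC)(CC)OCC(c1ccc(OCc5ccccc5)c(OCc5ccccc5)c1)Oc2cc(OCc5ccccc5)cc(OCc5ccccc5)c2C(OC)c2c(OCc5ccccc5)c(Br)c3c(c2OCc5ccccc5)[C@H](c2c(OCc5ccccc5)cc(OCc5ccccc5)c4c2O[C@H](c2ccc(OCc5ccccc5)c(OCc5ccccc5)c2)[C@@H](OCc5ccccc5)C4)[C@@H](O[Si](C)(C)C(C)(C)C)[C@@H](c2ccc(OCc5ccccc5)c(OCc5ccccc5)c2)O3 | intermediate
24 | primary alcohol (TES removed) | OCC(c1ccc(OCc5ccccc5)c(OCc5ccccc5)c1)Oc2cc(OCc5ccccc5)cc(OCc5ccccc5)c2C(OC)c2c(OCc5ccccc5)c(Br)c3c(c2OCc5ccccc5)[C@H](c2c(OCc5ccccc5)cc(OCc5ccccc5)c4c2O[C@H](c2ccc(OCc5ccccc5)c(OCc5ccccc5)c2)[C@@H](OCc5ccccc5)C4)[C@@H](O[Si](C)(C)C(C)(C)C)[C@@H](c2ccc(OCc5ccccc5)c(OCc5ccccc5)c2)O3 | intermediate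
25 | α-aryloxy-α-aryl acetaldehyde | O=CC(c1ccc(OCc5ccccc5)c(OCc5ccccc5)c1)Oc2cc(OCc5ccccc5)cc(OCc5ccccc5)c2C(OC)c2c(OCc5ccccc5)c(Br)c3c(c2OCc5ccccc5)[C@H](c2c(OCc5ccccc5)cc(OCc5ccccc5)c4c2O[C@H](c2ccc(OCc5ccccc5)c(OCc5ccccc5)c2)[C@@H](OCc5ccccc5)C4)[C@@H](O[Si](C)(C)C(C)(C)C)[C@@H](c2ccc(OCc5ccccc5)c(OCc5ccccc5)c2)O3 | intermediate
26 | 3,4,5-tris(benzyloxy)benzoic acid | OC(=O)c1cc(OCc5ccccc5)c(OCc5ccccc5)c(OCc5ccccc5)c1 | starting material
27 | 3,4,5-tris(benzyloxy)benzoyl chloride | ClC(=O)c1cc(OCc5ccccc5)c(OCc5ccccc5)c(OCc5ccccc5)c1 | intermediate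
28 | lithium (Z)-enolate of 25 (formed in the flask) | [Li]O/C=C(/c1ccc(OCc5ccccc5)c(OCc5ccccc5)c1)Oc2cc(OCc5ccccc5)cc(OCc5ccccc5)c2C(OC)c2c(OCc5ccccc5)c(Br)c3c(c2OCc5ccccc5)[C@H](c2c(OCc5ccccc5)cc(OCc5ccccc5)c4c2O[C@H](c2ccc(OCc5ccccc5)c(OCc5ccccc5)c2)[C@@H](OCc5ccccc5)C4)[C@@H](O[Si](C)(C)C(C)(C)C)[C@@H](c2ccc(OCc5ccccc5)c(OCc5ccccc5)c2)O3 | intermediate
29 | (Z)-enol gallate, carbinol as methyl ether (key-step precursor) | O=C(O/C=C(/c1ccc(OCc5ccccc5)c(OCc5ccccc5)c1)Oc2cc(OCc5ccccc5)cc(OCc5ccccc5)c2C(OC)c2c(OCc5ccccc5)c(Br)c3c(c2OCc5ccccc5)[C@H](c2c(OCc5ccccc5)cc(OCc5ccccc5)c4c2O[C@H](c2ccc(OCc5ccccc5)c(OCc5ccccc5)c2)[C@@H](OCc5ccccc5)C4)[C@@H](O[Si](C)(C)C(C)(C)C)[C@@H](c2ccc(OCc5ccccc5)c(OCc5ccccc5)c2)O3)c1cc(OCc5ccccc5)c(OCc5ccccc5)c(OCc5ccccc5)c1 | intermediate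
30 | diarylmethyl cation from 29 (formed in the flask) | O=C(O/C=C(/c1ccc(OCc5ccccc5)c(OCc5ccccc5)c1)Oc2cc(OCc5ccccc5)cc(OCc5ccccc5)c2[CH+]c2c(OCc5ccccc5)c(Br)c3c(c2OCc5ccccc5)[C@H](c2c(OCc5ccccc5)cc(OCc5ccccc5)c4c2O[C@H](c2ccc(OCc5ccccc5)c(OCc5ccccc5)c2)[C@@H](OCc5ccccc5)C4)[C@@H](O[Si](C)(C)C(C)(C)C)[C@@H](c2ccc(OCc5ccccc5)c(OCc5ccccc5)c2)O3)c1cc(OCc5ccccc5)c(OCc5ccccc5)c(OCc5ccccc5)c1 | intermediate
31 | cis-fused 2-aryl-1,3-dioxolan-2-ylium ion across C2–C3 of the new ring (formed in the flask) | [C+]6(c1cc(OCc5ccccc5)c(OCc5ccccc5)c(OCc5ccccc5)c1)O[C@@H]1[C@@H](c2c(OCc5ccccc5)c(Br)c3c(c2OCc5ccccc5)[C@H](c2c(OCc5ccccc5)cc(OCc5ccccc5)c4c2O[C@H](c2ccc(OCc5ccccc5)c(OCc5ccccc5)c2)[C@@H](OCc5ccccc5)C4)[C@@H](O[Si](C)(C)C(C)(C)C)[C@@H](c2ccc(OCc5ccccc5)c(OCc5ccccc5)c2)O3)c2c(OCc5ccccc5)cc(OCc5ccccc5)cc2O[C@@]1(O6)c1ccc(OCc5ccccc5)c(OCc5ccccc5)c1 | intermediate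
32 | benzylated trimer: gallate on unit T, TBS on unit M, Br at C8 of unit M (key-step product) | O=C(O[C@@H]1[C@@H](c2c(OCc5ccccc5)c(Br)c3c(c2OCc5ccccc5)[C@H](c2c(OCc5ccccc5)cc(OCc5ccccc5)c4c2O[C@H](c2ccc(OCc5ccccc5)c(OCc5ccccc5)c2)[C@@H](OCc5ccccc5)C4)[C@@H](O[Si](C)(C)C(C)(C)C)[C@@H](c2ccc(OCc5ccccc5)c(OCc5ccccc5)c2)O3)c2c(OCc5ccccc5)cc(OCc5ccccc5)cc2O[C@@H]1c1ccc(OCc5ccccc5)c(OCc5ccccc5)c1)c1cc(OCc5ccccc5)c(OCc5ccccc5)c(OCc5ccccc5)c1 | intermediate
33 | trimer with free 3-OH on unit M | O=C(O[C@@H]1[C@@H](c2c(OCc5ccccc5)c(Br)c3c(c2OCc5ccccc5)[C@H](c2c(OCc5ccccc5)cc(OCc5ccccc5)c4c2O[C@H](c2ccc(OCc5ccccc5)c(OCc5ccccc5)c2)[C@@H](OCc5ccccc5)C4)[C@@H](O)[C@@H](c2ccc(OCc5ccccc5)c(OCc5ccccc5)c2)O3)c2c(OCc5ccccc5)cc(OCc5ccccc5)cc2O[C@@H]1c1ccc(OCc5ccccc5)c(OCc5ccccc5)c1)c1cc(OCc5ccccc5)c(OCc5ccccc5)c(OCc5ccccc5)c1 | intermediate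
34 | fully benzylated 8-bromo trimer bis-gallate | O=C(O[C@@H]1[C@@H](c2c(OCc5ccccc5)c(Br)c3c(c2OCc5ccccc5)[C@H](c2c(OCc5ccccc5)cc(OCc5ccccc5)c4c2O[C@H](c2ccc(OCc5ccccc5)c(OCc5ccccc5)c2)[C@@H](OCc5ccccc5)C4)[C@@H](OC(=O)c2cc(OCc5ccccc5)c(OCc5ccccc5)c(OCc5ccccc5)c2)[C@@H](c2ccc(OCc5ccccc5)c(OCc5ccccc5)c2)O3)c2c(OCc5ccccc5)cc(OCc5ccccc5)cc2O[C@@H]1c1ccc(OCc5ccccc5)c(OCc5ccccc5)c1)c1cc(OCc5ccccc5)c(OCc5ccccc5)c(OCc5ccccc5)c1 | intermediate
35 | CNP0112921.1 | O=C(O[C@@H]1[C@@H](c2c(O)cc3c(c2O)[C@H](c2c(O)cc(O)c4c2O[C@H](c2ccc(O)c(O)c2)[C@@H](O)C4)[C@@H](OC(=O)c2cc(O)c(O)c(O)c2)[C@@H](c2ccc(O)c(O)c2)O3)c2c(O)cc(O)cc2O[C@@H]1c1ccc(O)c(O)c1)c1cc(O)c(O)c(O)c1 | target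

## Step count and risks

Total: 24 steps. Longest linear sequence: 15 steps (13 → 14 → 16 → 17 → 18 → 19 → 20 → 22 → 23 → 24 → 25 → 29 → 32 → 33 → 34 → 35). From (−)-epicatechin the count is 14.

**Step 21 (key step, proposed new method).**
- *Most likely failure:* poor facial discrimination between the two mirror-related trans,cis manifolds. The stereocentres of unit M are remote and the phosphate is only ion-paired, so a mixture of diastereomers may form.
- *Further risks:* hydride transfer to the diaryl cation before it cyclises; loss of the C3 proton from the oxocarbenium to a 4H-chromene, which would scramble C3; hydride entry syn to the gallate if bridging is weak.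
- *Fallback (known chemistry):* the classical C4→C6 arylation. From 10, iodine–magnesium exchange and protonation (i-PrMgCl·LiCl, then MeOH) would give the iodine-free 8-bromo dimer F1, whose unit M has C6 as its only open ring A position. From 6, acylation with 27 (DMAP, Et3N) would give the 4β-(2-ethoxyethoxy) 3-O-gallate electrophile F2. TMSOTf in CH2Cl2 at −78 °C would then join C4 of F2 to C6 of unit M of F1, trans to the participating gallate, and the product is 32, where the route resumes. C6 of unit B can compete in this coupling, so a regioisomer separation has to be expected.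

**Step 20.**
- *Most likely failure:* erosion of enol geometry. If chelation is weak, the enolate forms as a mixture and acylation fixes the unwanted E isomer, which the analysis of step 21 assigns to the 3,4-cis series. Acylation on the alkoxide generated by any retro-addition is a lesser risk.
- *Fallback:* separate geometry setting from acylation. From 25, LiHMDS and TBSCl in THF/DMPU would give the silyl enol ether, from which the Z isomer F3 is separated on silica (the E isomer is hydrolysed back to 25 and recycled). From 27, KF with 18-crown-6 would give 3,4,5-tris(benzyloxy)benzoyl fluoride F4. Fluoride-catalysed acyl exchange (F4, catalytic TBAF) on F3 should then deliver 29 with retention of the double-bond geometry.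

**Step 15.**
- *Most likely failure:* incomplete addition. Both partners are di-ortho-oxygenated, so forming the tetra-ortho-substituted carbinol may be slow enough for the Grignard reagent to be lost by protonation or to attack a benzylic position.
- *Fallback:* attach the side chain after the C–C bond. The arylmagnesium species 21 from 10 would be added to the sodium phenoxide of 12, a smaller and chelating aldehyde, to give the ortho-hydroxy carbinol F5. O-Alkylation of its phenol with 16 (K2CO3) would give the ester F6. LiAlH4 would reduce it (or any lactone formed from it) to the diol F7. Selective silylation of the primary hydroxyl (TESCl, imidazole) returns to 22.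

**Step 7.**
- *Most likely failure:* loss or migration of iodine. Aryl iodides on phloroglucinol-type rings are prone to ipso-protonation by the triflic acid that the coupling generates. The doubly halogenated electrophile may also ionise sluggishly.
- *Fallback:* give up the iodine handle. Step 6 would be stopped after the bromination and 8 isolated. Coupling of 8 with 3 under the same conditions would give the 8-bromo dimer F1 directly. F1 then follows the classical arylation with F2 described for step 21 and rejoins the route at 32.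

**Step 24.**
- *Most likely failure:* incomplete or unselective global deprotection. Nineteen benzyl ethers and one hindered aryl bromide must all be cleaved; bromide and amine salts can slow the catalyst, and unbuffered HBr would cleave interflavan bonds.
- *Fallback:* remove the halogen first under neutral radical conditions. From 34, Bu3SnH and AIBN in toluene at 90 °C would give the bromine-free benzylated bis-gallate F8. Plain hydrogenolysis (H2, Pd(OH)2/C, THF/MeOH) of F8, with no amine present, would then give 35.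

## Further compounds

F1 | step 21 | 8-bromo-3-O-TBS-5,7,3',4'-tetra-O-benzyl-(−)-epicatechin-(4β→8)-3,5,7,3',4'-penta-O-benzyl-(+)-catechin (C6–H on unit M) | c2c(OCc5ccccc5)c(Br)c3c(c2OCc5ccccc5)[C@H](c2c(OCc5ccccc5)cc(OCc5ccccc5)c4c2O[C@H](c2ccc(OCc5ccccc5)c(OCc5ccccc5)c2)[C@@H](OCc5ccccc5)C4)[C@@H](O[Si](C)(C)C(C)(C)C)[C@@H](c2ccc(OCc5ccccc5)c(OCc5ccccc5)c2)O3
F2 | step 21 | 3-O-[3,4,5-tris(benzyloxy)benzoyl]-5,7,3',4'-tetra-O-benzyl-4β-(2-ethoxyethoxy)-(−)-epicatechin | O=C(O[C@@H]1[C@@H](OCCOCC)c2c(OCc5ccccc5)cc(OCc5ccccc5)cc2O[C@@H]1c1ccc(OCc5ccccc5)c(OCc5ccccc5)c1)c1cc(OCc5ccccc5)c(OCc5ccccc5)c(OCc5ccccc5)c1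
F3 | step 20 | (Z)-tert-butyldimethylsilyl enol ether of 25 | CC(C)(C)[Si](C)(C)O/C=C(/c1ccc(OCc5ccccc5)c(OCc5ccccc5)c1)Oc2cc(OCc5ccccc5)cc(OCc5ccccc5)c2C(OC)c2c(OCc5ccccc5)c(Br)c3c(c2OCc5ccccc5)[C@H](c2c(OCc5ccccc5)cc(OCc5ccccc5)c4c2O[C@H](c2ccc(OCc5ccccc5)c(OCc5ccccc5)c2)[C@@H](OCc5ccccc5)C4)[C@@H](O[Si](C)(C)C(C)(C)C)[C@@H](c2ccc(OCc5ccccc5)c(OCc5ccccc5)c2)O3
F4 | step 20 | 3,4,5-tris(benzyloxy)benzoyl fluoride | FC(=O)c1cc(OCc5ccccc5)c(OCc5ccccc5)c(OCc5ccccc5)c1
F5 | step 15 | [2,4-bis(benzyloxy)-6-hydroxyphenyl](MB-6-yl)methanol | Oc1cc(OCc5ccccc5)cc(OCc5ccccc5)c1C(O)c2c(OCc5ccccc5)c(Br)c3c(c2OCc5ccccc5)[C@H](c2c(OCc5ccccc5)cc(OCc5ccccc5)c4c2O[C@H](c2ccc(OCc5ccccc5)c(OCc5ccccc5)c2)[C@@H](OCc5ccccc5)C4)[C@@H](O[Si](C)(C)C(C)(C)C)[C@@H](c2ccc(OCc5ccccc5)c(OCc5ccccc5)c2)O3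
F6 | step 15 | benzyl 2-[3,4-bis(benzyloxy)phenyl]-2-{3,5-bis(benzyloxy)-2-[hydroxy(MB-6-yl)methyl]phenoxy}acetate | O=C(OCc5ccccc5)C(c1ccc(OCc5ccccc5)c(OCc5ccccc5)c1)Oc2cc(OCc5ccccc5)cc(OCc5ccccc5)c2C(O)c2c(OCc5ccccc5)c(Br)c3c(c2OCc5ccccc5)[C@H](c2c(OCc5ccccc5)cc(OCc5ccccc5)c4c2O[C@H](c2ccc(OCc5ccccc5)c(OCc5ccccc5)c2)[C@@H](OCc5ccccc5)C4)[C@@H](O[Si](C)(C)C(C)(C)C)[C@@H](c2ccc(OCc5ccccc5)c(OCc5ccccc5)c2)O3
F7 | step 15 | 2-[3,4-bis(benzyloxy)phenyl]-2-{3,5-bis(benzyloxy)-2-[hydroxy(MB-6-yl)methyl]phenoxy}ethan-1-ol | OCC(c1ccc(OCc5ccccc5)c(OCc5ccccc5)c1)Oc2cc(OCc5ccccc5)cc(OCc5ccccc5)c2C(O)c2c(OCc5ccccc5)c(Br)c3c(c2OCc5ccccc5)[C@H](c2c(OCc5ccccc5)cc(OCc5ccccc5)c4c2O[C@H](c2ccc(OCc5ccccc5)c(OCc5ccccc5)c2)[C@@H](OCc5ccccc5)C4)[C@@H](O[Si](C)(C)C(C)(C)C)[C@@H](c2ccc(OCc5ccccc5)c(OCc5ccccc5)c2)O3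
F0 | step 7 | none | none
F8 | step 24 | bromine-free fully benzylated trimer bis-gallate | O=C(O[C@@H]1[C@@H](c2c(OCc5ccccc5)cc3c(c2OCc5ccccc5)[C@H](c2c(OCc5ccccc5)cc(OCc5ccccc5)c4c2O[C@H](c2ccc(OCc5ccccc5)c(OCc5ccccc5)c2)[C@@H](OCc5ccccc5)C4)[C@@H](OC(=O)c2cc(OCc5ccccc5)c(OCc5ccccc5)c(OCc5ccccc5)c2)[C@@H](c2ccc(OCc5ccccc5)c(OCc5ccccc5)c2)O3)c2c(OCc5ccccc5)cc(OCc5ccccc5)cc2O[C@@H]1c1ccc(OCc5ccccc5)c(OCc5ccccc5)c1)c1cc(OCc5ccccc5)c(OCc5ccccc5)c(OCc5ccccc5)c1
A1 | alternative 1 | unit T flavan carrying the new arene (C8a OH, C4a diethyl acetal, C5 OTIPS, C7 OBn, C8 H) | CC(C)(C)[Si](C)(C)O[C@@H]1[C@@H](c2c(OCc5ccccc5)cc(O)c(C(OCC)OCC)c2O[Si](C(C)C)(C(C)C)C(C)C)c2c(OCc5ccccc5)cc(OCc5ccccc5)cc2O[C@@H]1c1ccc(OCc5ccccc5)c(OCc5ccccc5)c1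
A2 | alternative 1 | 3-benzyloxy-2-(3-O-TBS-5,7,3',4'-tetra-O-benzyl-epicatechin-4β-yl)cyclobut-2-en-1-one | CC(C)(C)[Si](C)(C)O[C@@H]1[C@@H](C2=C(OCc5ccccc5)CC2=O)c2c(OCc5ccccc5)cc(OCc5ccccc5)cc2O[C@@H]1c1ccc(OCc5ccccc5)c(OCc5ccccc5)c1
A3 | alternative 1 | (3,3-diethoxyprop-1-yn-1-yl)oxytriisopropylsilane | CCOC(OCC)C#CO[Si](C(C)C)(C(C)C)C(C)C
A4 | alternative 2 | benzylated trimer with free 3-hydroxyl on unit M and gallate on unit T | O=C(O[C@@H]1[C@@H](c2c(OCc5ccccc5)cc3c(c2OCc5ccccc5)[C@H](c2c(OCc5ccccc5)cc(OCc5ccccc5)c4c2O[C@H](c2ccc(OCc5ccccc5)c(OCc5ccccc5)c2)[C@@H](OCc5ccccc5)C4)[C@@H](O)[C@@H](c2ccc(OCc5ccccc5)c(OCc5ccccc5)c2)O3)c2c(OCc5ccccc5)cc(OCc5ccccc5)cc2O[C@@H]1c1ccc(OCc5ccccc5)c(OCc5ccccc5)c1)c1cc(OCc5ccccc5)c(OCc5ccccc5)c(OCc5ccccc5)c1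
A5 | alternative 2 | aryl ether of the unit T gallate-substituted 3,5-dibenzyloxyphenol with the trans-epoxide bearing catechin C8 | O=C(O[C@@H]1[C@@H](c2c(OCc5ccccc5)cc(O[C@H](c3ccc(OCc5ccccc5)c(OCc5ccccc5)c3)[C@@H]3O[C@H]3c6c(OCc5ccccc5)cc(OCc5ccccc5)c4c6O[C@H](c6ccc(OCc5ccccc5)c(OCc5ccccc5)c6)[C@@H](OCc5ccccc5)C4)cc2OCc5ccccc5)c2c(OCc5ccccc5)cc(OCc5ccccc5)cc2O[C@@H]1c1ccc(OCc5ccccc5)c(OCc5ccccc5)c1)c1cc(OCc5ccccc5)c(OCc5ccccc5)c(OCc5ccccc5)c1
A6 | alternative 3 | 5,7-dibenzyloxy-4-(MB-6-yl)-3,4-dihydrocoumarin | O=C1C[C@@H](c2c(OCc5ccccc5)c(Br)c3c(c2OCc5ccccc5)[C@H](c2c(OCc5ccccc5)cc(OCc5ccccc5)c4c2O[C@H](c2ccc(OCc5ccccc5)c(OCc5ccccc5)c2)[C@@H](OCc5ccccc5)C4)[C@@H](O[Si](C)(C)C(C)(C)C)[C@@H](c2ccc(OCc5ccccc5)c(OCc5ccccc5)c2)O3)c2c(OCc5ccccc5)cc(OCc5ccccc5)cc2O1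
A7 | alternative 3 | 4,6-dibenzyloxy-3-(MB-6-yl)indan-1-one | O=C1C[C@@H](c2c(OCc5ccccc5)c(Br)c3c(c2OCc5ccccc5)[C@H](c2c(OCc5ccccc5)cc(OCc5ccccc5)c4c2O[C@H](c2ccc(OCc5ccccc5)c(OCc5ccccc5)c2)[C@@H](OCc5ccccc5)C4)[C@@H](O[Si](C)(C)C(C)(C)C)[C@@H](c2ccc(OCc5ccccc5)c(OCc5ccccc5)c2)O3)c2c(OCc5ccccc5)cc(OCc5ccccc5)cc12
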